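(The runs come from a simulation with constants of no real substance; the scatter is artificial.)

You cannot read the end of green or grey off the runs: the last reading stands at 48.0 h, the question at 3.0 d, and the partner charges differ.

| flask | left-handed substrate | right-handed substrate | partner | free catalyst | impurity | remark | time |
|---|---|---|---|---|---|---|---|
| dawn | 0.20 M | 0.20 M | 0.74 equiv | 0.11 mol% | 79 µM | run made earlier |  |
| summer | 0.20 M | 0.20 M | 1.3 equiv | 0.11 mol% | 79 µM | run made earlier |  |
| green | 0.20 M | 0.20 M | 0.600 equiv | 0.11 mol% | 79 µM |  | 3.0 d |
| grey | 0.20 M | 0.20 M | 1.20 equiv | 0.11 mol% | 79 µM |  | 3.0 d |

| run | time / h | right-handed substrate / % | left-handed substrate / % |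
|---|---|---|---|
| dawn | 4.00 | 51 | 46 |
| dawn | 6.00 | 51 | 47 |
| dawn | 12.0 | 49 | 46 |
| dawn | 20.0 | 46 | 46 |
| dawn | 30.0 | 46 | 40 |
| dawn | 48.0 | 47 | 39 |
| summer | 4.00 | 49 | 48 |
| summer | 6.00 | 49 | 46 |
| summer | 12.0 | 48 | 44 |
| summer | 20.0 | 47 | 36 |
| summer | 30.0 | 45 | 35 |
| summer | 48.0 | 42 | 31 |

(each reading ± 1.5 percentage points)

- free catalyst is single-handed; left-handed substrate and right-handed substrate are mirror images of each other, charged as a racemate, each of them at the stated concentration
- candidate steps: partner + free catalyst + left-handed substrate -> free catalyst + left-handed product; partner + free catalyst + right-handed substrate -> free catalyst + right-handed product; free catalyst + impurity -> spent catalyst; partner -> decomposed reagent; left-handed product <-> right-handed product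
- an excess is the difference of the two amounts in percent of their sum
- an excess is below zero if the other one leads

- which one finishes higher in excess of right-handed substrate over left-handed substrate among what is left of the two ("neither" within 2 percentage points) (green / grey / neither)
- excess of right-handed substrate over left-handed substrate among what is left of the two at the end, green
- excess of right-handed substrate over left-handed substrate among what is left of the two at the end, grey

The logs of what is left at the last summer reading give a rough selectivity factor of 2.74, so in summer left-handed substrate goes faster than right-handed substrate. Suppose each substrate falls in proportion to its own amount. Then the log of their ratio grows independently of how much substrate remains, and it should follow the partner.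

So define the skew per equivalent: ln(right-handed over left-handed substrate) divided by the equivalents of partner. At the last reading, dawn gives 0.252 and summer 0.234, close within the scatter.

But the skew drifts. Pooled, the two runs read 0.0736, 0.192 and 0.240 at 12.0 h, 30.0 h and 48.0 h. Each equal step therefore gains 0.412 of the step before, a rough reading. Continuing that fade to the asked time, I commit to a skew of 0.264.

Multiply by the equivalents and convert the log ratio into an excess. Green gets 7.90% and grey 15.7%, so grey leads by more than the margin.

The forecast also says grey, but with higher figures than mine: 9% for green and 17% for grey, from a factor where “with the slowing, multiplies this by about 1.2”.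

The simulation gives grey, with 7.27% for green and 14.9% for grey.

    partner + free catalyst + left-handed substrate → free catalyst + left-handed product (k = 513 L² mol⁻² h⁻¹)
    partner + free catalyst + right-handed substrate → free catalyst + right-handed product (k = 168 L² mol⁻² h⁻¹)
    free catalyst + impurity → spent catalyst (k = 20300 L mol⁻¹ h⁻¹)
    partner → decomposed reagent (k = 0.0198 h⁻¹)
    left-handed product ⇌ right-handed product (k = 0.237 h⁻¹)

Turned back, these excesses give skews of 0.243 for green and 0.250 for grey, both lower than my reckoned skew. The neighbour of grey charged with 4.80 equiv of partner, other charges and time held, reckons to 56.0%. That flask gives 59.5%, higher than reckoned, with left-handed substrate at 6.50% and right-handed substrate at 25.6% of the two charged together.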